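## Retrosynthetic overview

1. Target 11 ⇐ C4–OMe bond: para-methoxylative dearomatisation of phenol 9 (ring A), then fluoride release of the ring B phenol in the same flask.
2. 9 ⇐ aromatic Claisen rearrangement of allyl ether 8 ⇐ O-allylation of phenol 7.
3. 7 (C8 stereocentre) ⇐ iridium-catalysed asymmetric hydrogenation of E-1,2-diarylpropene 6.
4. 6 ⇐ Suzuki coupling of bromophenol 4 with Z-alkenyl boronate 5 ⇐ copper-catalysed protoboration of aryl propyne 3 ⇐ Sonogashira coupling of silylated bromoguaiacol 2 (from 1).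
5. No ring is built: ring B and ring A are both bought as benzenes; ring A is turned into the cyclohexadienone in the last step.

Labels: ring A is the ring that ends as the dienone, ring B is the guaiacyl ring. C4 is the quaternary ring carbon and C8 the side-chain methine; the target is (4R,8R).

Assumption: the facial sense of the two chiral catalysts is taken from the closest precedents ((S)-phosphinooxazoline iridium complex gives R at C8, as for E-1,2-diphenylpropene; (R,R)-iodoarene gives 4R). If either proves opposite, its mirror-image catalyst is used.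

Catalysts used below:
- [Ir(cod)(L)]BArF, with L = (S)-4-tert-butyl-2-[2-(di-o-tolylphosphanyl)phenyl]-4,5-dihydrooxazole and BArF = B[3,5-(CF3)2C6H3]4.
- ArI* = (R,R)-2,2'-[(2-iodo-1,3-phenylene)bis(oxy)]bis(N-mesitylpropanamide), SMILES C[C@@H](Oc1cccc(O[C@H](C)C(=O)Nc2c(C)cc(C)cc2C)c1I)C(=O)Nc1c(C)cc(C)cc1C.

## Route

Step 1
Reactants: 1 4-bromo-2-methoxyphenol
Product: 2 (4-bromo-2-methoxyphenoxy)triisopropylsilane
Conditions: TIPSCl (1.2 equiv), imidazole (2.5 equiv), DMF, rt to 40 °C
Reagents that add atoms: triisopropylsilyl chloride, CC(C)[Si](Cl)(C(C)C)C(C)C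
Why: Imidazole-promoted O-silylation; the bulky aryl triisopropylsilyl ether withstands the bases, the Pd/Cu/Ir catalysis, 190 °C and the oxidant used later, and is removable with fluoride.

Step 2
Reactants: 2 (4-bromo-2-methoxyphenoxy)triisopropylsilane
Product: 3 [2-methoxy-4-(prop-1-yn-1-yl)phenoxy]triisopropylsilane
Conditions: propyne (3 equiv, THF solution), PdCl2(PhCN)2 (3 mol%), P(t-Bu)3 (6 mol%), CuI (2 mol%), i-Pr2NH (2 equiv), 1,4-dioxane, rt, sealed vessel
Reagents that add atoms: propyne, CC#C
Why: Sonogashira coupling; the P(t-Bu)3-ligated palladium catalyst couples electron-rich aryl bromides at room temperature and the silyl ether is inert to the amine base.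

Step 3
Reactants: 3 [2-methoxy-4-(prop-1-yn-1-yl)phenoxy]triisopropylsilane; 4 4-bromo-3-methoxyphenol
Product: 6 3-methoxy-4-[(E)-1-{3-methoxy-4-[(triisopropylsilyl)oxy]phenyl}prop-1-en-2-yl]phenol, via Z-alkenyl pinacol boronate 5 (not isolated)
Conditions: CuCl (5 mol%), Xantphos (5 mol%), NaOt-Bu (10 mol%), B2pin2 (1.1 equiv), MeOH (2 equiv), THF, rt; then 4 (0.95 equiv), Pd(OAc)2 (3 mol%), SPhos (6 mol%), aq K3PO4 (3 equiv), 70 °C
Reagents that add atoms: bis(pinacolato)diboron, CC1(C)OB(OC1(C)C)B1OC(C)(C)C(C)(C)O1 (its boryl group is carried only by intermediate 5)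
Why: Copper-catalysed protoboration adds Cu–B syn across the alkyne with boron on the methyl-bearing carbon (the aryl-stabilised alkenyl copper is then protonated by MeOH), and the Suzuki–Miyaura coupling proceeds with retention, so the two aryl groups end up trans in a single E-alkene.

Step 4
Reactants: 6 3-methoxy-4-[(E)-1-{3-methoxy-4-[(triisopropylsilyl)oxy]phenyl}prop-1-en-2-yl]phenol
Product: 7 3-methoxy-4-[(2R)-1-{3-methoxy-4-[(triisopropylsilyl)oxy]phenyl}propan-2-yl]phenol
Conditions: [Ir(cod)(L)]BArF (1 mol%), H2 (50 bar), CH2Cl2, rt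
Reagents that add atoms: none
Why: Iridium N,P-ligand (Pfaltz-type) asymmetric hydrogenation of an unfunctionalised E-1,2-diarylpropene, the benchmark substrate class for these catalysts; catalyst-controlled face selection sets C8 as R, and the aryl silyl ether and phenol are not reduced.

Step 5
Reactants: 7 3-methoxy-4-[(2R)-1-{3-methoxy-4-[(triisopropylsilyl)oxy]phenyl}propan-2-yl]phenol
Product: 8 {2-methoxy-4-[(2R)-2-[2-methoxy-4-(prop-2-en-1-yloxy)phenyl]propyl]phenoxy}triisopropylsilane
Conditions: allyl bromide (1.3 equiv), K2CO3 (2 equiv), acetone, reflux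
Reagents that add atoms: allyl bromide, C=CCBr
Why: Williamson etherification of the only free phenol; the hindered aryl silyl ether is stable to K2CO3 in acetone and C8 is untouched.

Step 6
Reactants: 8 {2-methoxy-4-[(2R)-2-[2-methoxy-4-(prop-2-en-1-yloxy)phenyl]propyl]phenoxy}triisopropylsilane
Product: 9 5-methoxy-4-[(2R)-1-{3-methoxy-4-[(triisopropylsilyl)oxy]phenyl}propan-2-yl]-2-(prop-2-en-1-yl)phenol
Conditions: PhNEt2, 190 °C, argon, 6 h
Reagents that add atoms: none
Why: Aromatic Claisen rearrangement ([3,3]-sigmatropic shift, then tautomerisation); the allyl group goes to the open ortho carbon para to OMe because the other ortho carbon is flanked by the methoxy group, whose methyl is pushed towards it by the neighbouring sec-alkyl substituent.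

Step 7
Reactants: 9 5-methoxy-4-[(2R)-1-{3-methoxy-4-[(triisopropylsilyl)oxy]phenyl}propan-2-yl]-2-(prop-2-en-1-yl)phenol
Product: 11 (4R)-4-[(2R)-1-(4-hydroxy-3-methoxyphenyl)propan-2-yl]-4,5-dimethoxy-2-(prop-2-en-1-yl)cyclohexa-2,5-dien-1-one, via silyl-protected dienone 10 (not isolated)
Conditions: ArI* (10 mol%), dried mCPBA (1.1 equiv), MeOH–CH2Cl2 (1:4), −20 °C; Me2S (0.2 equiv) to destroy excess peracid; then KHF2 (3 equiv), MeOH, rt
Reagents that add atoms: methanol, CO
Why: Proposed new method: mCPBA oxidises the C2-symmetric lactamide iodoarene to its trivalent-iodine form, which binds the phenol oxygen of 9; in the weakly ionising medium at −20 °C methanol attacks the para carbon C4 of this O-bound iodanyl phenoxide in an associative SN2'-type displacement of ArI*, and the helical pocket formed by the two hydrogen-bonded mesityl amide arms blocks one ring face while an amide carbonyl relays hydrogen-bonded MeOH to the other, overriding the weak 1,2-induction from C8 to set C4 as R; the closest known reactions are the non-selective PhI(OAc)2/MeOH para-quinol ether synthesis and chiral-iodoarene-catalysed enantioselective spirolactonising and hydroxylative phenol dearomatisations, none of which delivers methanol intermolecularly with catalyst control next to an existing stereocentre; KHF2 in MeOH then cleaves the aryl silyl ether without touching the dienone or the allyl group.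

## Compound list

1 | 4-bromo-2-methoxyphenol | COc1cc(Br)ccc1O | starting material
2 | (4-bromo-2-methoxyphenoxy)triisopropylsilane | COc1cc(Br)ccc1O[Si](C(C)C)(C(C)C)C(C)C | intermediate
3 | [2-methoxy-4-(prop-1-yn-1-yl)phenoxy]triisopropylsilane | CC#Cc1ccc(O[Si](C(C)C)(C(C)C)C(C)C)c(OC)c1 | intermediate
4 | 4-bromo-3-methoxyphenol | COc1cc(O)ccc1Br | starting material
5 | {2-methoxy-4-[(Z)-2-(4,4,5,5-tetramethyl-1,3,2-dioxaborolan-2-yl)prop-1-en-1-yl]phenoxy}triisopropylsilane | CC1(C)OB(/C(C)=C/c2ccc(O[Si](C(C)C)(C(C)C)C(C)C)c(OC)c2)OC1(C)C | intermediate (not isolated)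
6 | 3-methoxy-4-[(E)-1-{3-methoxy-4-[(triisopropylsilyl)oxy]phenyl}prop-1-en-2-yl]phenol | COc1cc(O)ccc1/C(C)=C/c1ccc(O[Si](C(C)C)(C(C)C)C(C)C)c(OC)c1 | intermediate
7 | 3-methoxy-4-[(2R)-1-{3-methoxy-4-[(triisopropylsilyl)oxy]phenyl}propan-2-yl]phenol | COc1cc(O)ccc1[C@H](C)Cc1ccc(O[Si](C(C)C)(C(C)C)C(C)C)c(OC)c1 | intermediate
8 | {2-methoxy-4-[(2R)-2-[2-methoxy-4-(prop-2-en-1-yloxy)phenyl]propyl]phenoxy}triisopropylsilane | C=CCOc1ccc([C@H](C)Cc2ccc(O[Si](C(C)C)(C(C)C)C(C)C)c(OC)c2)c(OC)c1 | intermediate
9 | 5-methoxy-4-[(2R)-1-{3-methoxy-4-[(triisopropylsilyl)oxy]phenyl}propan-2-yl]-2-(prop-2-en-1-yl)phenol | C=CCc1cc([C@H](C)Cc2ccc(O[Si](C(C)C)(C(C)C)C(C)C)c(OC)c2)c(OC)cc1O | intermediate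
10 | (4R)-4,5-dimethoxy-4-[(2R)-1-{3-methoxy-4-[(triisopropylsilyl)oxy]phenyl}propan-2-yl]-2-(prop-2-en-1-yl)cyclohexa-2,5-dien-1-one | C=CCC1=C[C@](OC)([C@H](C)Cc2ccc(O[Si](C(C)C)(C(C)C)C(C)C)c(OC)c2)C(OC)=CC1=O | intermediate (not isolated)
11 | (4R)-4-[(2R)-1-(4-hydroxy-3-methoxyphenyl)propan-2-yl]-4,5-dimethoxy-2-(prop-2-en-1-yl)cyclohexa-2,5-dien-1-one | C=CCC1=C[C@](OC)([C@H](C)Cc2ccc(O)c(OC)c2)C(OC)=CC1=O | target

## Step count and risks

Total step count: 7. Longest linear sequence: 7 (1 to 11; 4 is bought).

Three steps most likely to fail: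

**Step 7 (the new dearomatisation).** Facial control at a carbon para to the iodine-bound oxygen is unproven. A dissociative phenoxenium pathway would erode it, and ortho attack of MeOH or spirocyclisation by ring B could compete. Fallback with known chemistry, setting out from 9: oxidation with PhI(OAc)2 in MeOH at 0 °C, the standard non-selective para-quinol ether formation, gives silyl dienone 10 together with its C4 epimer (4S)-4,5-dimethoxy-4-[(2R)-1-{3-methoxy-4-[(triisopropylsilyl)oxy]phenyl}propan-2-yl]-2-(prop-2-en-1-yl)cyclohexa-2,5-dien-1-one F1. The two diastereomers are separated by chromatography, with preparative HPLC if needed. F1 is returned to phenol 9 by reductive aromatisation with Zn dust in acetic acid and resubmitted. The fallback comes back to the route at 10, which is desilylated with KHF2 in MeOH as in the second stage of step 7 to give 11.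

**Step 6 (Claisen regioselectivity).** Some allyl migration to the ortho carbon between the oxygen and the methoxy group is possible, and the two allylphenols may be hard to separate. Fallback, setting out from 7 and bypassing steps 5 and 6: NBS (1.0 equiv) in MeCN at −20 °C brominates ring A at its most activated open position, ortho to OH and para to OMe, to give 2-bromo-5-methoxy-4-[(2R)-1-{3-methoxy-4-[(triisopropylsilyl)oxy]phenyl}propan-2-yl]phenol F2. Stille coupling with allyltributylstannane (Bu3SnCH2CH=CH2) and Pd(PPh3)4 in DMF at 90 °C then places the allyl group unambiguously. The fallback comes back to the route at 9.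

**Step 4 (asymmetric hydrogenation).** The ortho-methoxy group twists ring A out of the alkene plane and the free phenol may slow or deselect the iridium catalyst, so the ee could be insufficient. Fallback, setting out from 6: hydrogenation over Pd/C (H2, 1 atm, EtOAc) gives the racemate, that is 7 together with its enantiomer 3-methoxy-4-[(2S)-1-{3-methoxy-4-[(triisopropylsilyl)oxy]phenyl}propan-2-yl]phenol F3. Resolution by preparative chiral SFC then gives 7. The fallback comes back to the route at 7.

## Further compounds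

F1 | step 7 | (4S)-4,5-dimethoxy-4-[(2R)-1-{3-methoxy-4-[(triisopropylsilyl)oxy]phenyl}propan-2-yl]-2-(prop-2-en-1-yl)cyclohexa-2,5-dien-1-one | C=CCC1=C[C@@](OC)([C@H](C)Cc2ccc(O[Si](C(C)C)(C(C)C)C(C)C)c(OC)c2)C(OC)=CC1=O
F2 | step 6 | 2-bromo-5-methoxy-4-[(2R)-1-{3-methoxy-4-[(triisopropylsilyl)oxy]phenyl}propan-2-yl]phenol | COc1cc(O)c(Br)cc1[C@H](C)Cc1ccc(O[Si](C(C)C)(C(C)C)C(C)C)c(OC)c1
F3 | step 4 | 3-methoxy-4-[(2S)-1-{3-methoxy-4-[(triisopropylsilyl)oxy]phenyl}propan-2-yl]phenol | COc1cc(O)ccc1[C@@H](C)Cc1ccc(O[Si](C(C)C)(C(C)C)C(C)C)c(OC)c1
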